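A direct plan would set C8 by an auxiliary-controlled alkylation and lactonise to the β-(arylmethyl)-γ-butyrolactone A1. It would then add the ring B benzaldehyde to the lactone enolate, hydrogenolyse to the trans-dibenzylbutyrolactone A2, reduce to the 1,4-diol A3 and turn both CH2OH groups into CH3 through the bis-sulfonate A4. Its weakest steps would be:
- the double deoxygenation of the diol, because the mono-sulfonate would close to the tetrahydrofuran and two hydride displacements at β-branched primary carbons would be needed;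
- the hydrogenolytic removal of the aldol hydroxyl, because it would also strip every benzyl ether and force a second protection;
- the auxiliary sequence to A1, because it would spend about eight operations on one stereocentre.

Sauriol B is an acyclic 8–8′ lignan: its whole stereochemical content is the pair of methyl-bearing carbons C8/C8′ in an unfunctionalised chain between ring A (syringyl) and ring B (3-methoxycatechol). Both centres are therefore drawn from sp2 carbons. The two C6–C3 halves are joined at C8–C8′, the bond of the biosynthetic dimerisation, by alkenyl–alkenyl cross-coupling, and a single iridium-catalysed double asymmetric hydrogenation of the resulting (1E,3E)-1,4-diaryl-2,3-dimethylbutadiene sets both centres under catalyst control. The methyl groups are carbon-bound from the start, so no oxygen has to be removed from C9/C9′, no auxiliary is used, and the benzyl ethers are put on once and taken off once.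

Key step: step 8

Assumption: C8 and C8′ are the methyl-bearing carbons next to ring A and ring B; the (S)-configured phosphinooxazoline–iridium catalyst is taken to reduce each ArCH=C(CH3)– unit in the sense known for (E)-1,2-diphenylpropene (R centre), and the (R)-ligand would be used if a trial showed the opposite sense.

Step 1
Reactants: 1 4-bromo-2,6-dimethoxyphenol
Product: 2 2-(benzyloxy)-5-bromo-1,3-dimethoxybenzene
Conditions: BnBr (1.2 equiv), K2CO3 (2 equiv), DMF, 60 °C
Reagents that add atoms: benzyl bromide, BrCc1ccccc1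
Why: Williamson O-benzylation of the phenoxide, with the aryl bromide inert to K2CO3 in DMF.

Step 2
Reactants: 2 2-(benzyloxy)-5-bromo-1,3-dimethoxybenzene; 3 propyne
Product: 4 2-(benzyloxy)-1,3-dimethoxy-5-(prop-1-yn-1-yl)benzene
Conditions: propyne (ca. 1 M in THF, 3 equiv), PdCl2(MeCN)2 (2 mol%), XPhos (6 mol%), Cs2CO3 (2.5 equiv), MeCN, 70 °C, sealed tube
Reagents that add atoms: none
Why: Copper-free Sonogashira coupling, in which the bulky electron-rich biarylphosphine lets zerovalent palladium insert into the electron-rich aryl bromide and the absence of copper avoids oxidative dimerisation of propyne.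

Step 3
Reactants: 4 2-(benzyloxy)-1,3-dimethoxy-5-(prop-1-yn-1-yl)benzene
Product: 5 (Z)-2-{1-[4-(benzyloxy)-3,5-dimethoxyphenyl]prop-1-en-2-yl}-4,4,5,5-tetramethyl-1,3,2-dioxaborolane (aryl cis to CH3, trans to boron)
Conditions: B2pin2 (1.1 equiv), CuCl (5 mol%), P(p-tol)3 (6 mol%), NaOtBu (15 mol%), MeOH (2 equiv), THF, rt
Reagents that add atoms: bis(pinacolato)diboron, CC1(C)OB(OC1(C)C)B1OC(C)(C)C(C)(C)O1
Why: Copper-catalysed formal hydroboration (syn borylcupration, then protonation by methanol with retention), in which copper goes to the aryl-bearing carbon and boron to the methyl-bearing carbon, so H and boron end cis and the olefin geometry is fixed.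

Step 4
Reactants: 6 3,4-dihydroxy-5-methoxybenzaldehyde
Product: 7 3,4-bis(benzyloxy)-5-methoxybenzaldehyde
Conditions: BnBr (2.4 equiv), K2CO3 (3 equiv), DMF, 60 °C, N2
Reagents that add atoms: benzyl bromide, BrCc1ccccc1
Why: Williamson etherification of both catechol hydroxyls gives a base-stable, non-enolisable aldehyde.

Step 5
Reactants: 7 3,4-bis(benzyloxy)-5-methoxybenzaldehyde
Product: 8 1,2-bis(benzyloxy)-5-(2,2-dibromoethenyl)-3-methoxybenzene
Conditions: CBr4 (2 equiv), PPh3 (4 equiv), CH2Cl2, 0 °C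
Reagents that add atoms: carbon tetrabromide, BrC(Br)(Br)Br
Why: Ramirez dibromo-olefination (first stage of the Corey–Fuchs sequence), a Wittig reaction of the ylide Ph3P=CBr2 formed in the flask that leaves benzyl ethers untouched at 0 °C.

Step 6
Reactants: 5 (Z)-2-{1-[4-(benzyloxy)-3,5-dimethoxyphenyl]prop-1-en-2-yl}-4,4,5,5-tetramethyl-1,3,2-dioxaborolane; 8 1,2-bis(benzyloxy)-5-(2,2-dibromoethenyl)-3-methoxybenzene
Product: 9 1,2-bis(benzyloxy)-5-{(1Z,3E)-4-[4-(benzyloxy)-3,5-dimethoxyphenyl]-2-bromo-3-methylbuta-1,3-dien-1-yl}-3-methoxybenzene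
Conditions: 5 (1.05 equiv), Pd2(dba)3 (2.5 mol%), P(2-furyl)3 (15 mol%), Cs2CO3 (3 equiv), THF–H2O 10:1, 60 °C
Reagents that add atoms: none
Why: trans-Selective Suzuki–Miyaura mono-coupling of a 1,1-dibromoalkene, in which zerovalent palladium inserts faster into the C–Br bond trans to the aryl group, the weakly donating trifurylphosphine stops at the mono-coupled stage and the boronate couples with retention, so the C8–C8′ bond forms with the 3E olefin and the remaining bromine cis to ring B.

Step 7
Reactants: 9 1,2-bis(benzyloxy)-5-{(1Z,3E)-4-[4-(benzyloxy)-3,5-dimethoxyphenyl]-2-bromo-3-methylbuta-1,3-dien-1-yl}-3-methoxybenzene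
Product: 10 1,2-bis(benzyloxy)-5-{(1E,3E)-4-[4-(benzyloxy)-3,5-dimethoxyphenyl]-2,3-dimethylbuta-1,3-dien-1-yl}-3-methoxybenzene
Conditions: MeZnCl (2 M in THF, 2 equiv), Pd(PtBu3)2 (3 mol%), THF, rt
Reagents that add atoms: methylzinc chloride, C[Zn]Cl
Why: Negishi methylation of the 2-bromo-1,3-diene, for which the bulky monophosphine complex couples hindered alkenyl bromides with retention, so CH3 takes the place cis to ring B and the (1E,3E)-diene results.

Step 8
Reactants: 10 1,2-bis(benzyloxy)-5-{(1E,3E)-4-[4-(benzyloxy)-3,5-dimethoxyphenyl]-2,3-dimethylbuta-1,3-dien-1-yl}-3-methoxybenzene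
Product: 13 1,2-bis(benzyloxy)-5-{(2R,3R)-4-[4-(benzyloxy)-3,5-dimethoxyphenyl]-2,3-dimethylbutyl}-3-methoxybenzene, via C8-reduced monoene 11 (not isolated), via C8′-reduced monoene 12 (not isolated)
Conditions: H2 (50 bar), [Ir(cod)(L)][B(3,5-(CF3)2C6H3)4] (2 mol%; L = (S)-4-tert-butyl-2-[2-(di-o-tolylphosphino)phenyl]-4,5-dihydrooxazole), CH2Cl2, rt
Reagents that add atoms: none
Why: After hydrogenation of the cod ligand the cationic iridium N,P complex binds one trisubstituted olefin next to its hydrides, and migratory insertion followed by reductive elimination delivers both hydrogens to one face (syn 1,2-addition), first to monoenes 11 and 12 and then to 13. The closest known reaction type is the iridium–phosphinooxazoline hydrogenation of unfunctionalised (E)-trisubstituted aryl alkenes and of aryl-substituted conjugated dienes; no ring is closed. Each new stereocentre (C8 and C8′) is set by the ligand, which orients the olefin by the position of its single vinylic hydrogen, so each ArCH=C(CH3)– unit should be reduced from the same topological face and give the R centre. Because the two olefins of the s-trans diene are related by a local twofold axis, the same facial preference at both gives the like (R,R) isomer; one catalyst error would give the unlike diastereomer, in principle separable, and not the enantiomer, which raises the enantiomeric purity of the (R,R) product. The step needs 1,2- and not 1,4-addition (these catalysts engage one olefin at a time, and a tetrasubstituted 1,4-adduct would not be reduced further) and catalyst control over the allylic centre in the second reduction (both olefins are (E)-1-aryl-2-methylalkenes, a favourable class for these catalysts). Aryl benzyl and methyl ethers neither bind the cationic metal nor undergo hydrogenolysis under these homogeneous conditions.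

Step 9
Reactants: 13 1,2-bis(benzyloxy)-5-{(2R,3R)-4-[4-(benzyloxy)-3,5-dimethoxyphenyl]-2,3-dimethylbutyl}-3-methoxybenzene
Product: 14 sauriol B, 5-[(2R,3R)-4-(4-hydroxy-3,5-dimethoxyphenyl)-2,3-dimethylbutyl]-3-methoxybenzene-1,2-diol
Conditions: H2 (1 atm), 10% Pd/C, EtOAc–MeOH, rt; filter under Ar
Reagents that add atoms: none
Why: Heterogeneous hydrogenolysis of the three aryl benzyl ethers releases the catechol and the syringyl phenol, while the methyl ethers, the saturated chain and both stereocentres are not reaction sites.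

## Compound list

1 | 4-bromo-2,6-dimethoxyphenol | COc1cc(Br)cc(OC)c1O | starting material
2 | 2-(benzyloxy)-5-bromo-1,3-dimethoxybenzene | COc1cc(Br)cc(OC)c1OCc1ccccc1 | intermediate
3 | propyne | CC#C | starting material
4 | 2-(benzyloxy)-1,3-dimethoxy-5-(prop-1-yn-1-yl)benzene | CC#Cc1cc(OC)c(OCc2ccccc2)c(OC)c1 | intermediate
5 | (Z)-2-{1-[4-(benzyloxy)-3,5-dimethoxyphenyl]prop-1-en-2-yl}-4,4,5,5-tetramethyl-1,3,2-dioxaborolane | C/C(B1OC(C)(C)C(C)(C)O1)=C\c1cc(OC)c(OCc2ccccc2)c(OC)c1 | intermediate
6 | 3,4-dihydroxy-5-methoxybenzaldehyde | COc1cc(C=O)cc(O)c1O | starting material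
7 | 3,4-bis(benzyloxy)-5-methoxybenzaldehyde | COc1cc(C=O)cc(OCc2ccccc2)c1OCc1ccccc1 | intermediate
8 | 1,2-bis(benzyloxy)-5-(2,2-dibromoethenyl)-3-methoxybenzene | COc1cc(C=C(Br)Br)cc(OCc2ccccc2)c1OCc1ccccc1 | intermediate
9 | 1,2-bis(benzyloxy)-5-{(1Z,3E)-4-[4-(benzyloxy)-3,5-dimethoxyphenyl]-2-bromo-3-methylbuta-1,3-dien-1-yl}-3-methoxybenzene | COc1cc(/C=C(\Br)/C(C)=C/c2cc(OC)c(OCc3ccccc3)c(OC)c2)cc(OCc2ccccc2)c1OCc1ccccc1 | intermediate
10 | 1,2-bis(benzyloxy)-5-{(1E,3E)-4-[4-(benzyloxy)-3,5-dimethoxyphenyl]-2,3-dimethylbuta-1,3-dien-1-yl}-3-methoxybenzene | COc1cc(/C=C(\C)/C(C)=C/c2cc(OC)c(OCc3ccccc3)c(OC)c2)cc(OCc2ccccc2)c1OCc1ccccc1 | intermediate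
11 | 2-(benzyloxy)-5-{(2R,3E)-4-[3,4-bis(benzyloxy)-5-methoxyphenyl]-2,3-dimethylbut-3-en-1-yl}-1,3-dimethoxybenzene (C8-reduced monoene) | COc1cc(/C=C(\C)[C@H](C)Cc2cc(OC)c(OCc3ccccc3)c(OC)c2)cc(OCc2ccccc2)c1OCc1ccccc1 | intermediate
12 | 1,2-bis(benzyloxy)-5-{(2R,3E)-4-[4-(benzyloxy)-3,5-dimethoxyphenyl]-2,3-dimethylbut-3-en-1-yl}-3-methoxybenzene (C8′-reduced monoene) | COc1cc(C[C@@H](C)/C(C)=C/c2cc(OC)c(OCc3ccccc3)c(OC)c2)cc(OCc2ccccc2)c1OCc1ccccc1 | intermediate
13 | 1,2-bis(benzyloxy)-5-{(2R,3R)-4-[4-(benzyloxy)-3,5-dimethoxyphenyl]-2,3-dimethylbutyl}-3-methoxybenzene | COc1cc(C[C@@H](C)[C@H](C)Cc2cc(OC)c(OCc3ccccc3)c(OC)c2)cc(OCc2ccccc2)c1OCc1ccccc1 | intermediate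
14 | sauriol B, 5-[(2R,3R)-4-(4-hydroxy-3,5-dimethoxyphenyl)-2,3-dimethylbutyl]-3-methoxybenzene-1,2-diol | COc1cc(C[C@@H](C)[C@H](C)Cc2cc(OC)c(O)c(OC)c2)cc(O)c1O | target

Total step count: 9. Longest linear sequence: 7 steps (steps 1, 2, 3, 6, 7, 8, 9 from compound 1).

Steps most likely to fail:

Step 8. The catalyst could lose control in the second reduction, where the new allylic centre may oppose it and give the unlike isomer, or 1,4-addition could lead to a tetrasubstituted olefin. The two centres would then be set one at a time by reagent control and joined by stereospecific 1,2-metallate shifts; the fallback sets out from dibromide 8 and aryl bromide 2 and returns at 13.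
- n-BuLi (2.1 equiv, THF, −78 °C) and then MeI would convert 8 into 1,2-bis(benzyloxy)-3-methoxy-5-(prop-1-yn-1-yl)benzene F1 (Corey–Fuchs alkynylation with methyl quench).
- The borylation conditions of step 3 would give (Z)-2-{1-[3,4-bis(benzyloxy)-5-methoxyphenyl]prop-1-en-2-yl}-4,4,5,5-tetramethyl-1,3,2-dioxaborolane F2.
- Asymmetric hydrogenation of this single olefin, with the iridium catalyst of step 8 or its enantiomer as needed, would give 2-{(2R)-1-[3,4-bis(benzyloxy)-5-methoxyphenyl]propan-2-yl}-4,4,5,5-tetramethyl-1,3,2-dioxaborolane F3.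
- Homologation with lithiated ethyl 2,4,6-triisopropylbenzoate (s-BuLi, the sparteine enantiomer that gives the S boron-bearing centre, Et2O, −78 °C → rt) would give 2-{(2S,3R)-4-[3,4-bis(benzyloxy)-5-methoxyphenyl]-3-methylbutan-2-yl}-4,4,5,5-tetramethyl-1,3,2-dioxaborolane F4.
- Matteson insertion of ClCH2Li (BrCH2Cl, n-BuLi, −78 °C) would give 2-{(2R,3R)-4-[3,4-bis(benzyloxy)-5-methoxyphenyl]-2,3-dimethylbutyl}-4,4,5,5-tetramethyl-1,3,2-dioxaborolane F5.
- B-alkyl Suzuki–Miyaura coupling of F5 with aryl bromide 2 (Pd(OAc)2, RuPhos, K3PO4, toluene–H2O, 80 °C) would give 13.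

Step 6. Over-coupling to the triene, protodeboronation of the hindered α-methyl alkenyl boronate, or base-induced loss of HBr to an enyne could occur. The polarity of the coupling would then be reversed so that no dihalide is involved; the fallback sets out from boronate 5 and returns at diene 10, which also makes step 7 unnecessary.
- CuBr2 (3 equiv, MeOH–H2O, 80 °C) would convert 5 with retention into (E)-2-(benzyloxy)-5-(2-bromoprop-1-en-1-yl)-1,3-dimethoxybenzene F6.
- The ring B alkenyl boronate F2 would be made from 8 through F1 as described under step 8.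
- Suzuki–Miyaura coupling of F6 with F2 (Pd(dppf)Cl2, K3PO4, dioxane–H2O, 80 °C) would give 10.

Step 7. Oxidative addition at the hindered bromide cis to ring B could be slow, or the dienylpalladium intermediate could isomerise. The bromine would then be exchanged for lithium; the fallback sets out from bromodiene 9 and returns at 10.
- t-BuLi (2.1 equiv, THF, −78 °C) would give the configurationally stable {(1E,3E)-1-[3,4-bis(benzyloxy)-5-methoxyphenyl]-4-[4-(benzyloxy)-3,5-dimethoxyphenyl]-3-methylbuta-1,3-dien-2-yl}lithium F7.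
- MeI would alkylate F7 with retention to give 10.

## Further compounds

F1 | step 8 | 1,2-bis(benzyloxy)-3-methoxy-5-(prop-1-yn-1-yl)benzene | CC#Cc1cc(OC)c(OCc2ccccc2)c(OCc2ccccc2)c1
F2 | step 8 | (Z)-2-{1-[3,4-bis(benzyloxy)-5-methoxyphenyl]prop-1-en-2-yl}-4,4,5,5-tetramethyl-1,3,2-dioxaborolane | C/C(B1OC(C)(C)C(C)(C)O1)=C\c1cc(OC)c(OCc2ccccc2)c(OCc2ccccc2)c1
F3 | step 8 | 2-{(2R)-1-[3,4-bis(benzyloxy)-5-methoxyphenyl]propan-2-yl}-4,4,5,5-tetramethyl-1,3,2-dioxaborolane | COc1cc(C[C@@H](C)B2OC(C)(C)C(C)(C)O2)cc(OCc2ccccc2)c1OCc1ccccc1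
F4 | step 8 | 2-{(2S,3R)-4-[3,4-bis(benzyloxy)-5-methoxyphenyl]-3-methylbutan-2-yl}-4,4,5,5-tetramethyl-1,3,2-dioxaborolane | COc1cc(C[C@@H](C)[C@H](C)B2OC(C)(C)C(C)(C)O2)cc(OCc2ccccc2)c1OCc1ccccc1
F5 | step 8 | 2-{(2R,3R)-4-[3,4-bis(benzyloxy)-5-methoxyphenyl]-2,3-dimethylbutyl}-4,4,5,5-tetramethyl-1,3,2-dioxaborolane | COc1cc(C[C@@H](C)[C@H](C)CB2OC(C)(C)C(C)(C)O2)cc(OCc2ccccc2)c1OCc1ccccc1
F6 | step 6 | (E)-2-(benzyloxy)-5-(2-bromoprop-1-en-1-yl)-1,3-dimethoxybenzene | C/C(Br)=C\c1cc(OC)c(OCc2ccccc2)c(OC)c1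
F7 | step 7 | {(1E,3E)-1-[3,4-bis(benzyloxy)-5-methoxyphenyl]-4-[4-(benzyloxy)-3,5-dimethoxyphenyl]-3-methylbuta-1,3-dien-2-yl}lithium | COc1cc(/C=C(\[Li])/C(C)=C/c2cc(OC)c(OCc3ccccc3)c(OC)c2)cc(OCc2ccccc2)c1OCc1ccccc1
A1 | direct plan | (4R)-4-{[4-(benzyloxy)-3,5-dimethoxyphenyl]methyl}oxolan-2-one | O=C1OC[C@H](Cc2cc(OC)c(OCc3ccccc3)c(OC)c2)C1
A2 | direct plan | (3R,4R)-3-[(3,4-dihydroxy-5-methoxyphenyl)methyl]-4-[(4-hydroxy-3,5-dimethoxyphenyl)methyl]oxolan-2-one | O=C1OC[C@H](Cc2cc(OC)c(O)c(OC)c2)[C@H]1Cc1cc(OC)c(O)c(O)c1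
A3 | direct plan | (2R,3R)-2-{[3,4-bis(benzyloxy)-5-methoxyphenyl]methyl}-3-{[4-(benzyloxy)-3,5-dimethoxyphenyl]methyl}butane-1,4-diol | COc1cc(C[C@@H](CO)[C@H](CO)Cc2cc(OC)c(OCc3ccccc3)c(OC)c2)cc(OCc2ccccc2)c1OCc1ccccc1
A4 | direct plan | (2R,3R)-2-{[3,4-bis(benzyloxy)-5-methoxyphenyl]methyl}-3-{[4-(benzyloxy)-3,5-dimethoxyphenyl]methyl}butane-1,4-diyl dimethanesulfonate | COc1cc(C[C@@H](COS(C)(=O)=O)[C@H](COS(C)(=O)=O)Cc2cc(OC)c(OCc3ccccc3)c(OC)c2)cc(OCc2ccccc2)c1OCc1ccccc1
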